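**Plan**

- Retrosynthesis cuts the C9 glycidate ester, the 4,5-epoxide, the O6–C12 lactone bond together with the C11=C13 methylene, and the C8/C9 oxygens. It then opens the ten-membered ring across C6–C7 by a retro-[3,3] shift that re-forms C4–C9 of a cyclohexenol.
- Enabling feature (germacrane numbering): C9(=O)–C8–C7–C6 with C5=C4 is the δ,ε-unsaturated ketone pattern left by an oxy-Cope shift, and C9–C10=C1–C2–C3–C4 can be a cyclohexene that holds C1=C10 cis.
- The cyclohexenol is cut at C9–C8 (alkenyl addition), C5=C6 (olefination and C–O coupling), C10–C14 (hydroxymethylation) and the C4 quaternary centre (allylation).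
- Forward: the cyclohexenone ring is built from 2-methylcyclohexanone, the Z-alkenyl arm from but-3-yn-1-ol is added at C9, the enol ether arm is completed, the ring grows from six to ten atoms (step 16), the lactone closes in step 27 and the epoxide comes last.
- Stereochemistry: C4 from the (S)-PHOX-controlled allylation; the C9 carbinol (arms cis) by chelation to a C5 hydroxymethyl group; C6 and C7 from the chair of the [3,3] shift; C8 by outer-face enolate hydroxylation then Mitsunobu inversion; C9 by Felkin–Anh reduction; the epoxide by outer-face attack on the Z-alkene; the glycidate from (S)-2-methylglycidol.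

Key step: step 16

Remark: germacrane numbering is used throughout (ring C1–C10, C14 on C10, C15 on C4, C11–C13 on C7); the target SMILES is read as a cis 4,5-epoxide, a cis-fused 6,7-lactone, C8–O cis and C9–O trans to the C7 substituent.
Remark: any minor enantiomer carried from step 2 becomes a separable diastereomer once the enantiopure glycidate is attached in step 21.

**Route**

Step 1
Reactants: 1 2-methylcyclohexanone; 2 allyl chloroformate
Product: 4 allyl 2-methylcyclohex-1-en-1-yl carbonate, via potassium enolate 3 (not isolated)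
Conditions: t-BuOK, DMF, 25 °C (equilibration); then 2, 0 °C
Reagents that add atoms: none
Why: Enol carbonate formation by O-acylation, in which equilibration favours the tetrasubstituted potassium enolate and the hard chloroformate reacts at oxygen; the minor regioisomeric carbonate is removed by chromatography.

Step 2
Reactants: 4 allyl 2-methylcyclohex-1-en-1-yl carbonate
Product: 5 (S)-2-allyl-2-methylcyclohexan-1-one
Conditions: Pd2(dba)3 (2.5 mol %), (S)-t-BuPHOX (6 mol %), THF, 25 °C
Reagents that add atoms: none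
Why: Decarboxylative asymmetric allylic alkylation (Tsuji–Trost type), in which zerovalent palladium ionises the allyl carbonate, CO2 is lost and the ligand-bound allyl–enolate pair recombines at the substituted carbon, the (S)-ligand setting the quaternary C4 as S.

Step 3
Reactants: 5 (S)-2-allyl-2-methylcyclohexan-1-one
Product: 6 (S)-2-methyl-2-[(E)-prop-1-en-1-yl]cyclohexan-1-one
Conditions: RhCl3·3H2O (cat.), EtOH, 75 °C
Reagents that add atoms: none
Why: Metal hydride catalysed allyl-to-propenyl alkene isomerisation moves the double bond to the more stable internal E position, so that the later cleavage leaves a one-carbon arm on C4.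

Step 4
Reactants: 6 (S)-2-methyl-2-[(E)-prop-1-en-1-yl]cyclohexan-1-one
Product: 8 (S)-6-methyl-6-[(E)-prop-1-en-1-yl]cyclohex-2-en-1-one, via silyl enol ether 7 (not isolated)
Conditions: Me3SiOTf, Et3N, CH2Cl2, 0 °C; then Pd(OAc)2 (1.05 equiv), MeCN, 25 °C
Reagents that add atoms: none
Why: Saegusa–Ito dehydrogenation, in which the only enolisable side (C10) gives the silyl enol ether and palladation followed by β-hydride elimination installs the C10=C1 enone.

Step 5
Reactants: 8 (S)-6-methyl-6-[(E)-prop-1-en-1-yl]cyclohex-2-en-1-one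
Product: 9 (S)-2-(hydroxymethyl)-6-methyl-6-[(E)-prop-1-en-1-yl]cyclohex-2-en-1-one
Conditions: 37 % aq. HCHO, DMAP (cat.), THF–H2O, 25 °C
Reagents that add atoms: formaldehyde, C=O
Why: Morita–Baylis–Hillman reaction, in which DMAP adds to the β-unsubstituted enone, the enolate captures formaldehyde at C10 and loss of the catalyst returns the enone with C14 attached.

Step 6
Reactants: 9 (S)-2-(hydroxymethyl)-6-methyl-6-[(E)-prop-1-en-1-yl]cyclohex-2-en-1-one
Product: 10 (S)-6-methyl-6-[(E)-prop-1-en-1-yl]-2-{[(triisopropylsilyl)oxy]methyl}cyclohex-2-en-1-one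
Conditions: i-Pr3SiCl, imidazole, DMF, 25 °C
Reagents that add atoms: chlorotriisopropylsilane, CC(C)[Si](Cl)(C(C)C)C(C)C
Why: Silyl ether formation at the primary allylic alcohol, the bulky triisopropylsilyl group being chosen because it resists O-to-O migration to the neighbouring C9 alkoxide in steps 12 and 16.

Step 7
Reactants: 10 (S)-6-methyl-6-[(E)-prop-1-en-1-yl]-2-{[(triisopropylsilyl)oxy]methyl}cyclohex-2-en-1-one
Product: 12 (S)-1-methyl-2-oxo-3-{[(triisopropylsilyl)oxy]methyl}cyclohex-3-ene-1-carbaldehyde, via ozonide 11 (not isolated)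
Conditions: O3, CH2Cl2, −78 °C (Sudan Red 7B end point); then PPh3, −78 → 25 °C
Reagents that add atoms: ozone, [O-][O+]=O
Why: Ozonolysis with reductive work-up, in which ozone attacks the electron-rich propenyl alkene far faster than the electron-poor enone alkene and leaves the C5 aldehyde.

Step 8
Reactants: 12 (S)-1-methyl-2-oxo-3-{[(triisopropylsilyl)oxy]methyl}cyclohex-3-ene-1-carbaldehyde
Product: 13 (S)-6-(hydroxymethyl)-6-methyl-2-{[(triisopropylsilyl)oxy]methyl}cyclohex-2-en-1-one
Conditions: NaBH4, CH2Cl2–MeOH, −78 °C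
Reagents that add atoms: none
Why: Chemoselective borohydride reduction, the aldehyde reacting much faster at low temperature than the hindered conjugated ketone, to give the hydroxymethyl arm that directs step 12.

Step 9
Reactants: 14 but-3-yn-1-ol
Product: 15 (but-3-yn-1-yloxy)triisopropylsilane
Conditions: i-Pr3SiCl, imidazole, CH2Cl2, 25 °C
Reagents that add atoms: chlorotriisopropylsilane, CC(C)[Si](Cl)(C(C)C)C(C)C
Why: Silyl ether formation protects the primary alcohol for the organometallic steps.

Step 10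
Reactants: 15 (but-3-yn-1-yloxy)triisopropylsilane
Product: 16 [(4-iodobut-3-yn-1-yl)oxy]triisopropylsilane
Conditions: N-iodosuccinimide, AgNO3 (cat.), acetone, 25 °C, dark
Reagents that add atoms: N-iodosuccinimide, O=C1CCC(=O)N1I
Why: Silver-catalysed electrophilic iodination of the terminal alkyne through the silver acetylide.

Step 11
Reactants: 16 [(4-iodobut-3-yn-1-yl)oxy]triisopropylsilane
Product: 17 (Z)-[(4-iodobut-3-en-1-yl)oxy]triisopropylsilane
Conditions: 2-nitrobenzenesulfonyl hydrazide, Et3N, THF–i-PrOH, 25 °C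
Reagents that add atoms: none
Why: Diimide reduction, in which diimide formed in the flask transfers two hydrogens syn to the iodoalkyne and so gives the Z-vinyl iodide without C–I cleavage.

Step 12
Reactants: 13 (S)-6-(hydroxymethyl)-6-methyl-2-{[(triisopropylsilyl)oxy]methyl}cyclohex-2-en-1-one; 17 (Z)-[(4-iodobut-3-en-1-yl)oxy]triisopropylsilane
Product: 20 (1S,6S)-6-(hydroxymethyl)-6-methyl-2-{[(triisopropylsilyl)oxy]methyl}-1-{(Z)-4-[(triisopropylsilyl)oxy]but-1-en-1-yl}cyclohex-2-en-1-ol, via alkenyllithium 18 (not isolated), via alkenylmagnesium bromide 19 (not isolated)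
Conditions: 17 (2.4 equiv), t-BuLi (4.8 equiv), Et2O, −78 °C; MgBr2·OEt2, −78 → −40 °C; then 13, Et2O–CH2Cl2, −78 → −20 °C; aq. NH4Cl
Reagents that add atoms: none
Why: Chelation-controlled 1,2-addition of a Grignard reagent, in which the first equivalent forms the magnesium alkoxide of the C5 hydroxymethyl arm, its chelate with the C9 carbonyl holds that arm in the carbonyl plane and the C4 methyl pseudo-axial, and the Z-alkenyl group (formed with retention) therefore adds anti to the methyl and cis to the arm, setting C9 as S.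

Step 13
Reactants: 20 (1S,6S)-6-(hydroxymethyl)-6-methyl-2-{[(triisopropylsilyl)oxy]methyl}-1-{(Z)-4-[(triisopropylsilyl)oxy]but-1-en-1-yl}cyclohex-2-en-1-ol
Product: 21 (1R,2R)-2-hydroxy-1-methyl-3-{[(triisopropylsilyl)oxy]methyl}-2-{(Z)-4-[(triisopropylsilyl)oxy]but-1-en-1-yl}cyclohex-3-ene-1-carbaldehyde
Conditions: Dess–Martin periodinane, NaHCO3, CH2Cl2, 0 °C
Reagents that add atoms: none
Why: Dess–Martin oxidation converts the primary alcohol to the aldehyde and cannot touch the tertiary carbinol, while the quaternary α-carbon and the buffered non-basic medium prevent enolisation and retro-aldol cleavage.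

Step 14
Reactants: 21 (1R,2R)-2-hydroxy-1-methyl-3-{[(triisopropylsilyl)oxy]methyl}-2-{(Z)-4-[(triisopropylsilyl)oxy]but-1-en-1-yl}cyclohex-3-ene-1-carbaldehyde
Product: 22 (1S,6S)-6-methyl-6-[(E)-2-(4,4,5,5-tetramethyl-1,3,2-dioxaborolan-2-yl)ethenyl]-2-{[(triisopropylsilyl)oxy]methyl}-1-{(Z)-4-[(triisopropylsilyl)oxy]but-1-en-1-yl}cyclohex-2-en-1-ol
Conditions: Cl2CHB(pin), CrCl2, LiI, THF, 25 °C
Reagents that add atoms: 2-(dichloromethyl)-4,4,5,5-tetramethyl-1,3,2-dioxaborolane, ClC(Cl)B1OC(C)(C)C(C)(C)O1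
Why: Takai–Utimoto olefination, in which a geminal dichromium reagent adds to the hindered aldehyde and eliminates to the E-alkenylboronate, a process that tolerates the free tertiary alcohol.

Step 15
Reactants: 22 (1S,6S)-6-methyl-6-[(E)-2-(4,4,5,5-tetramethyl-1,3,2-dioxaborolan-2-yl)ethenyl]-2-{[(triisopropylsilyl)oxy]methyl}-1-{(Z)-4-[(triisopropylsilyl)oxy]but-1-en-1-yl}cyclohex-2-en-1-ol
Product: 23 (1S,6S)-6-{(E)-2-[(4-methoxybenzyl)oxy]ethenyl}-6-methyl-2-{[(triisopropylsilyl)oxy]methyl}-1-{(Z)-4-[(triisopropylsilyl)oxy]but-1-en-1-yl}cyclohex-2-en-1-ol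
Conditions: Cu(OAc)2 (2 equiv), Et3N, 4-methoxybenzyl alcohol (excess), 4 Å molecular sieves, air, 25 °C
Reagents that add atoms: 4-methoxybenzyl alcohol, COc1ccc(CO)cc1
Why: Chan–Lam-type oxidative C–O coupling, in which boron-to-copper transmetalation and C–O reductive elimination proceed with retention to give the E-enol ether under neutral room-temperature conditions that leave the tertiary alcohol un-ionised.

Step 16
Reactants: 23 (1S,6S)-6-{(E)-2-[(4-methoxybenzyl)oxy]ethenyl}-6-methyl-2-{[(triisopropylsilyl)oxy]methyl}-1-{(Z)-4-[(triisopropylsilyl)oxy]but-1-en-1-yl}cyclohex-2-en-1-ol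
Product: 26 (2Z,7Z,8R,9R)-8-[(4-methoxybenzyl)oxy]-7-methyl-2-{[(triisopropylsilyl)oxy]methyl}-9-{2-[(triisopropylsilyl)oxy]ethyl}cyclodeca-2,7-dien-1-one, via potassium alkoxide 24 (not isolated), via potassium enolate 25 (not isolated)
Conditions: KH (oil-free), 18-crown-6, THF, 0 → 25 °C; then aq. NH4Cl, −78 °C
Reagents that add atoms: none
Why: The crown-ether-separated potassium alkoxide weakens the C4–C9 bond, so the 1,5-diene C7=C8–C9–C4–C5=C6 undergoes a concerted [3,3] shift (anionic oxy-Cope rearrangement, well known for 1,2-dialkenylcyclohexanols) to the C8=C9 enolate, which is protonated to the ketone. The ten-membered ring is closed by sigmatropic four-atom ring expansion of the cyclohexene: C6–C7 forms within a six-membered chair array as C4–C9 breaks, and the cis C1=C10 alkene is carried over unchanged from the six-membered ring. In the chair open to the cis-dialkenyl carbinol, C10 and the C4 methyl are equatorial while C3 and the alkoxide are axial, and the axial C3 becomes cis to C6 in the new Z C4=C5 alkene. C6 is set by the E-enol ether (ether oxygen equatorial) and C7 by the Z-alkene (side chain axial), which together give the 6,7-cis pair, and the S centre at C4 with the S carbinol decides which enantiomeric chair is used, hence 6R,7R. The step needs this chair to win over the alternative chair with C10 axial (which would give the E alkene) and over boat arrays; the Z side chain would meet C10 in a 1,3-diaxial clash in the alternative chair, and the cis arms fixed in step 12 exclude the diequatorial pathway. The other conceivable [3,3] path through the ring alkene would need a bridged transition state, and the triisopropylsilyl group on O14 suppresses silyl transfer to the alkoxide.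

Step 17
Reactants: 26 (2Z,7Z,8R,9R)-8-[(4-methoxybenzyl)oxy]-7-methyl-2-{[(triisopropylsilyl)oxy]methyl}-9-{2-[(triisopropylsilyl)oxy]ethyl}cyclodeca-2,7-dien-1-one
Product: 28 10-hydroxy derivative of 26 (germacrane C8–OH, trans to the C7 side chain), via potassium enolate 27 (not isolated)
Conditions: KN(SiMe3)2, THF, −78 °C; then 2-(phenylsulfonyl)-3-phenyloxaziridine, −78 °C; aq. NH4Cl
Reagents that add atoms: 2-(phenylsulfonyl)-3-phenyloxaziridine, O=S(=O)(c1ccccc1)N1OC1c1ccccc1
Why: Enolate α-hydroxylation with an N-sulfonyloxaziridine after kinetic deprotonation at C8; with C7–H in the enolate plane and the C7–C6 ring bond perpendicular to it, the reagent should approach from the outer face of the ring, placing the hydroxyl trans to the C7 side chain, which is the C8 epimer that step 18 inverts.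

Step 18
Reactants: 28 10-hydroxy derivative of 26 (germacrane C8–OH, trans to the C7 side chain)
Product: 29 C8 acetate of inverted configuration (acetoxy cis to the C7 side chain, C9 ketone)
Conditions: PPh3, DIAD, AcOH, toluene, 0 → 25 °C
Reagents that add atoms: acetic acid, CC(=O)O
Why: Mitsunobu reaction, in which the alkoxyphosphonium of the α-ketol is displaced by acetate with SN2 inversion (displacement next to a carbonyl is fast), installing the C8 acetate cis to the C7 side chain.

Step 19
Reactants: 29 C8 acetate of inverted configuration (acetoxy cis to the C7 side chain, C9 ketone)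
Product: 30 C9 allylic alcohol (C9–OH trans to the C8 acetate)
Conditions: NaBH4, CeCl3·7H2O, MeOH, −78 °C
Reagents that add atoms: none
Why: Luche 1,2-reduction of the enone, in which hydride adds anti to the C8–OAc bond (Felkin–Anh) to give the C9 alcohol threo to the acetate, the low temperature preventing acetyl migration.

Step 20
Reactants: 31 (S)-2-methylglycidol
Product: 32 (R)-2-methyloxirane-2-carboxylic acid
Conditions: RuCl3·xH2O (cat.), NaIO4, MeCN–EtOAc–H2O, 0 → 25 °C
Reagents that add atoms: water, O; sodium periodate, [Na+].[O-]I(=O)(=O)=O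
Why: Ruthenium tetroxide oxidation of the primary alcohol to the acid leaves the quaternary epoxide centre untouched, the descriptor changing from S to R only through the priority rules.

Step 21
Reactants: 30 C9 allylic alcohol (C9–OH trans to the C8 acetate); 32 (R)-2-methyloxirane-2-carboxylic acid
Product: 34 C9 (R)-2-methylglycidate ester of 30, via mixed anhydride 33 (not isolated)
Conditions: 32, 2,4,6-trichlorobenzoyl chloride, Et3N, THF, 0 °C; then 30, DMAP, toluene, 25 °C
Reagents that add atoms: none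
Why: Yamaguchi esterification, in which DMAP attacks the less hindered glycidoyl carbonyl of the mixed anhydride and the acylpyridinium acylates the hindered allylic C9–OH with retention at C9 and at the glycidate centre.

Step 22
Reactants: 34 C9 (R)-2-methylglycidate ester of 30
Product: 35 C12,C14 diol
Conditions: HF·pyridine, pyridine, THF, 0 → 25 °C
Reagents that add atoms: none
Why: Fluoride-mediated desilylation under buffered acidic conditions removes both primary silyl ethers without acyl migration and spares the electron-poor glycidate epoxide, the esters and the 4-methoxybenzyl ether.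

Step 23
Reactants: 35 C12,C14 diol
Product: 36 dialdehyde (C12 aldehyde, C14 enal)
Conditions: Dess–Martin periodinane, NaHCO3, CH2Cl2, 0 → 25 °C
Reagents that add atoms: none
Why: Dess–Martin oxidation takes both primary alcohols to the aldehyde level in one buffered operation.

Step 24
Reactants: 36 dialdehyde (C12 aldehyde, C14 enal)
Product: 38 11(13)-methylene dialdehyde, via Mannich base 37 (not isolated)
Conditions: N,N-dimethylmethyleneiminium iodide, Et3N, CH2Cl2, 25 °C
Reagents that add atoms: N,N-dimethylmethyleneiminium iodide, C=[N+](C)C.[I-]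
Why: Mannich α-methylenation of an aldehyde, in which only the C12 aldehyde can enolise (towards C11) and its Mannich base loses dimethylamine by E1cB to give the C11=C13 methylene without strong base.

Step 25
Reactants: 38 11(13)-methylene dialdehyde
Product: 39 C12,C14 diacid
Conditions: NaClO2, NaH2PO4, 2-methyl-2-butene, t-BuOH–H2O, 0 → 25 °C
Reagents that add atoms: sodium chlorite, [Na+].[O-]Cl=O
Why: Pinnick oxidation converts both unsaturated aldehydes to the acids, the alkene scavenger removing hypochlorous acid so that the C4=C5 alkene and the benzylic ether survive.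

Step 26
Reactants: 39 C12,C14 diacid
Product: 40 C12,C14 dimethyl ester
Conditions: Me3SiCHN2, toluene–MeOH, 0 °C
Reagents that add atoms: (trimethylsilyl)diazomethane, C[Si](C)(C)C=[N+]=[N-]
Why: Esterification by diazomethane released in the flask methylates both acids under neutral conditions faster than any dipolar addition to the acrylates.

Step 27
Reactants: 40 C12,C14 dimethyl ester
Product: 42 4,5-alkene lactone (deoxy target), via hydroxy diester 41 (not isolated)
Conditions: DDQ, CH2Cl2–pH 7 buffer, 0 → 25 °C; then camphorsulfonic acid (cat.), CH2Cl2, 25 °C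
Reagents that add atoms: none
Why: Oxidative cleavage of the 4-methoxybenzyl ether by DDQ frees C6–OH, which under acid catalysis transesterifies the neighbouring C12 acrylate ester to the cis-fused five-membered lactone (5-exo-trig), the distant C14 ester staying untouched.

Step 28
Reactants: 42 4,5-alkene lactone (deoxy target)
Product: 43 target CNP0159450.1
Conditions: mCPBA, NaHCO3, CH2Cl2, 0 °C
Reagents that add atoms: 3-chloroperoxybenzoic acid, O=C(OO)c1cccc(Cl)c1
Why: Prilezhaev epoxidation touches only the electron-rich C4=C5 alkene and, with C6–H held in the alkene plane by allylic strain, should occur from the outer face anti to the C6–C7 ring bond, giving the cis epoxide with its oxygen trans to O6.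

**Compound list**

1 | 2-methylcyclohexanone | CC1CCCCC1=O | starting material
2 | allyl chloroformate | C=CCOC(=O)Cl | starting material
3 | potassium 2-methylcyclohex-1-en-1-olate | CC1=C([O-])CCCC1.[K+] | intermediate
4 | allyl 2-methylcyclohex-1-en-1-yl carbonate | C=CCOC(=O)OC1=C(C)CCCC1 | intermediate
5 | (S)-2-allyl-2-methylcyclohexan-1-one | O=C1CCCC[C@@]1(C)CC=C | intermediate
6 | (S)-2-methyl-2-[(E)-prop-1-en-1-yl]cyclohexan-1-one | O=C1CCCC[C@@]1(C)/C=C/C | intermediate
7 | (S)-trimethyl({6-methyl-6-[(E)-prop-1-en-1-yl]cyclohex-1-en-1-yl}oxy)silane | C[Si](C)(C)OC1=CCCC[C@@]1(C)/C=C/C | intermediate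
8 | (S)-6-methyl-6-[(E)-prop-1-en-1-yl]cyclohex-2-en-1-one | O=C1C=CCC[C@@]1(C)/C=C/C | intermediate
9 | (S)-2-(hydroxymethyl)-6-methyl-6-[(E)-prop-1-en-1-yl]cyclohex-2-en-1-one | O=C1C(CO)=CCC[C@@]1(C)/C=C/C | intermediate
10 | (S)-6-methyl-6-[(E)-prop-1-en-1-yl]-2-{[(triisopropylsilyl)oxy]methyl}cyclohex-2-en-1-one | O=C1C(CO[Si](C(C)C)(C(C)C)C(C)C)=CCC[C@@]1(C)/C=C/C | intermediate
11 | ozonide (1,2,4-trioxolane) of 10 at the propenyl group | O=C1C(CO[Si](C(C)C)(C(C)C)C(C)C)=CCC[C@@]1(C)C1OOC(C)O1 | intermediate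
12 | (S)-1-methyl-2-oxo-3-{[(triisopropylsilyl)oxy]methyl}cyclohex-3-ene-1-carbaldehyde | O=C1C(CO[Si](C(C)C)(C(C)C)C(C)C)=CCC[C@@]1(C)C=O | intermediate
13 | (S)-6-(hydroxymethyl)-6-methyl-2-{[(triisopropylsilyl)oxy]methyl}cyclohex-2-en-1-one | O=C1C(CO[Si](C(C)C)(C(C)C)C(C)C)=CCC[C@@]1(C)CO | intermediate
14 | but-3-yn-1-ol | C#CCCO | starting material
15 | (but-3-yn-1-yloxy)triisopropylsilane | C#CCCO[Si](C(C)C)(C(C)C)C(C)C | intermediate
16 | [(4-iodobut-3-yn-1-yl)oxy]triisopropylsilane | IC#CCCO[Si](C(C)C)(C(C)C)C(C)C | intermediate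
17 | (Z)-[(4-iodobut-3-en-1-yl)oxy]triisopropylsilane | I/C=C\CCO[Si](C(C)C)(C(C)C)C(C)C | intermediate
18 | (Z)-4-[(triisopropylsilyl)oxy]but-1-en-1-yllithium | [Li]/C=C\CCO[Si](C(C)C)(C(C)C)C(C)C | intermediate
19 | (Z)-4-[(triisopropylsilyl)oxy]but-1-en-1-ylmagnesium bromide | Br[Mg]/C=C\CCO[Si](C(C)C)(C(C)C)C(C)C | intermediate
20 | (1S,6S)-6-(hydroxymethyl)-6-methyl-2-{[(triisopropylsilyl)oxy]methyl}-1-{(Z)-4-[(triisopropylsilyl)oxy]but-1-en-1-yl}cyclohex-2-en-1-ol (alkenyl cis to CH2OH) | O[C@]1(/C=C\CCO[Si](C(C)C)(C(C)C)C(C)C)C(CO[Si](C(C)C)(C(C)C)C(C)C)=CCC[C@@]1(C)CO | intermediate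
21 | (1R,2R)-2-hydroxy-1-methyl-3-{[(triisopropylsilyl)oxy]methyl}-2-{(Z)-4-[(triisopropylsilyl)oxy]but-1-en-1-yl}cyclohex-3-ene-1-carbaldehyde (same spatial arrangement as 20) | O[C@]1(/C=C\CCO[Si](C(C)C)(C(C)C)C(C)C)C(CO[Si](C(C)C)(C(C)C)C(C)C)=CCC[C@@]1(C)C=O | intermediate
22 | (1S,6S)-6-methyl-6-[(E)-2-(4,4,5,5-tetramethyl-1,3,2-dioxaborolan-2-yl)ethenyl]-2-{[(triisopropylsilyl)oxy]methyl}-1-{(Z)-4-[(triisopropylsilyl)oxy]but-1-en-1-yl}cyclohex-2-en-1-ol | O[C@]1(/C=C\CCO[Si](C(C)C)(C(C)C)C(C)C)C(CO[Si](C(C)C)(C(C)C)C(C)C)=CCC[C@@]1(C)/C=C/B1OC(C)(C)C(C)(C)O1 | intermediate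
23 | (1S,6S)-6-{(E)-2-[(4-methoxybenzyl)oxy]ethenyl}-6-methyl-2-{[(triisopropylsilyl)oxy]methyl}-1-{(Z)-4-[(triisopropylsilyl)oxy]but-1-en-1-yl}cyclohex-2-en-1-ol (arms cis, OH cis to methyl) | O[C@]1(/C=C\CCO[Si](C(C)C)(C(C)C)C(C)C)C(CO[Si](C(C)C)(C(C)C)C(C)C)=CCC[C@@]1(C)/C=C/OCc1ccc(OC)cc1 | intermediate
24 | potassium alkoxide of 23 | [K+].[O-][C@]1(/C=C\CCO[Si](C(C)C)(C(C)C)C(C)C)C(CO[Si](C(C)C)(C(C)C)C(C)C)=CCC[C@@]1(C)/C=C/OCc1ccc(OC)cc1 | intermediate
25 | potassium enolate of 26 from the rearrangement (C8=C9, oxygen cis to C7) | COc1ccc(CO[C@@H]2[C@H](CCO[Si](C(C)C)(C(C)C)C(C)C)/C=C(\[O-])/C(CO[Si](C(C)C)(C(C)C)C(C)C)=C\CC/C(C)=C\2)cc1.[K+] | intermediate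
26 | (2Z,7Z,8R,9R)-8-[(4-methoxybenzyl)oxy]-7-methyl-2-{[(triisopropylsilyl)oxy]methyl}-9-{2-[(triisopropylsilyl)oxy]ethyl}cyclodeca-2,7-dien-1-one | COc1ccc(CO[C@@H]2[C@H](CCO[Si](C(C)C)(C(C)C)C(C)C)CC(=O)/C(CO[Si](C(C)C)(C(C)C)C(C)C)=C\CC/C(C)=C\2)cc1 | intermediate
27 | potassium enolate of 26 regenerated by base (C8=C9, geometry not assigned) | COc1ccc(CO[C@@H]2[C@H](CCO[Si](C(C)C)(C(C)C)C(C)C)C=C([O-])/C(CO[Si](C(C)C)(C(C)C)C(C)C)=C\CC/C(C)=C\2)cc1.[K+] | intermediate
28 | 10-hydroxy derivative of 26 (germacrane C8–OH trans to the C7 side chain) | COc1ccc(CO[C@@H]2[C@H](CCO[Si](C(C)C)(C(C)C)C(C)C)[C@@H](O)C(=O)/C(CO[Si](C(C)C)(C(C)C)C(C)C)=C\CC/C(C)=C\2)cc1 | intermediate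
29 | 10-acetoxy derivative of 26 with inverted C8 (acetoxy cis to the C7 side chain) | COc1ccc(CO[C@@H]2[C@H](CCO[Si](C(C)C)(C(C)C)C(C)C)[C@H](OC(C)=O)C(=O)/C(CO[Si](C(C)C)(C(C)C)C(C)C)=C\CC/C(C)=C\2)cc1 | intermediate
30 | C9 allylic alcohol from 29 (C9–OH trans to C8–OAc) | COc1ccc(CO[C@@H]2[C@H](CCO[Si](C(C)C)(C(C)C)C(C)C)[C@H](OC(C)=O)[C@@H](O)/C(CO[Si](C(C)C)(C(C)C)C(C)C)=C\CC/C(C)=C\2)cc1 | intermediate
31 | (S)-2-methylglycidol | OC[C@@]1(C)CO1 | starting material
32 | (R)-2-methyloxirane-2-carboxylic acid | OC(=O)[C@@]1(C)CO1 | intermediate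
33 | (R)-2-methyloxirane-2-carboxylic 2,4,6-trichlorobenzoic anhydride | O=C(OC(=O)c1c(Cl)cc(Cl)cc1Cl)[C@@]1(C)CO1 | intermediate
34 | C9 (R)-2-methylglycidate ester of 30 | COc1ccc(CO[C@@H]2[C@H](CCO[Si](C(C)C)(C(C)C)C(C)C)[C@H](OC(C)=O)[C@@H](OC(=O)[C@@]3(C)CO3)/C(CO[Si](C(C)C)(C(C)C)C(C)C)=C\CC/C(C)=C\2)cc1 | intermediate
35 | diol from 34 (free C12–OH and C14–OH) | COc1ccc(CO[C@@H]2[C@H](CCO)[C@H](OC(C)=O)[C@@H](OC(=O)[C@@]3(C)CO3)/C(CO)=C\CC/C(C)=C\2)cc1 | intermediate
36 | dialdehyde from 35 (C12 aldehyde, C14 enal) | COc1ccc(CO[C@@H]2[C@H](CC=O)[C@H](OC(C)=O)[C@@H](OC(=O)[C@@]3(C)CO3)/C(C=O)=C\CC/C(C)=C\2)cc1 | intermediate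
37 | Mannich base of 36 (dimethylaminomethyl group on C11) | COc1ccc(CO[C@@H]2[C@H](C(CN(C)C)C=O)[C@H](OC(C)=O)[C@@H](OC(=O)[C@@]3(C)CO3)/C(C=O)=C\CC/C(C)=C\2)cc1 | intermediate
38 | 11(13)-methylene dialdehyde | COc1ccc(CO[C@@H]2[C@H](C(=C)C=O)[C@H](OC(C)=O)[C@@H](OC(=O)[C@@]3(C)CO3)/C(C=O)=C\CC/C(C)=C\2)cc1 | intermediate
39 | C12,C14 diacid | COc1ccc(CO[C@@H]2[C@H](C(=C)C(=O)O)[C@H](OC(C)=O)[C@@H](OC(=O)[C@@]3(C)CO3)/C(C(=O)O)=C\CC/C(C)=C\2)cc1 | intermediate
40 | C12,C14 dimethyl ester | COc1ccc(CO[C@@H]2[C@H](C(=C)C(=O)OC)[C@H](OC(C)=O)[C@@H](OC(=O)[C@@]3(C)CO3)/C(C(=O)OC)=C\CC/C(C)=C\2)cc1 | intermediate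
41 | C6 alcohol from 40 (hydroxy diester) | O[C@@H]1[C@H](C(=C)C(=O)OC)[C@H](OC(C)=O)[C@@H](OC(=O)[C@@]2(C)CO2)/C(C(=O)OC)=C\CC/C(C)=C\1 | intermediate
42 | 4,5-alkene lactone (4Z; target without the epoxide oxygen) | C=C1C(=O)O[C@@H]2[C@H]1[C@H](OC(C)=O)[C@@H](OC(=O)[C@@]1(C)CO1)/C(C(=O)OC)=C\CC/C(C)=C\2 | intermediate
43 | CNP0159450.1: 8-acetoxy-9-[(R)-2-methylglycidoyloxy]-4,5-cis-epoxy-1(10)-cis-germacra-1(10),11(13)-dien-6,12-olide 14-oic acid methyl ester | C=C1C(=O)O[C@@H]2[C@H]1[C@H](OC(C)=O)[C@@H](OC(=O)[C@@]1(C)CO1)/C(C(=O)OC)=C\CC[C@@]1(C)O[C@@H]21 | target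

**Step count**

Total steps: 28. Longest linear sequence: 24 (steps 1–8, 12–19, 21–28); steps 9–11 and step 20 are side branches.

**Steps most likely to fail**

1. Step 16 (ring expansion). The chair that carries an axial alkoxide and an axial side chain may be reached only slowly, so that fragmentation of the alkoxide, silyl transfer or rearrangement through boat arrays erodes the yield and the C6/C7 control. Fallback: starting from 23, the tertiary alcohol is silylated (Me3SiOTf, 2,6-lutidine) to the trimethylsilyl ether of 23 F1, and this neutral substrate is rearranged thermally (siloxy-Cope, degassed o-dichlorobenzene, about 200 °C). This should lead through the same chair, without any charged oxygen, to the trimethylsilyl enol ether of 26 F2. Mild methanolysis (K2CO3, MeOH) of it returns to the route at 26.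

2. Step 12 (directed alkenyl addition). Incomplete chelation would lower the facial selectivity, and the bulky alkenylmagnesium reagent may add in conjugate fashion or merely act as a base. Fallback: starting from 13 and the alkyne 15, the lithium acetylide of 15 (n-BuLi, then CeCl3) is added to the magnesium alkoxide of 13. The slim, linear nucleophile adds strictly 1,2 and anti to the pseudo-axial methyl, giving the propargylic diol F3. Z-selective semi-hydrogenation (Pd on CaCO3 poisoned with Pb(OAc)2, quinoline, H2) then returns to the route at 20.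

3. Step 17 (C8 hydroxylation). The outer-face preference of the enolate oxidation may be weak or reversed, giving mixed C8 epimers. Fallback: both epimers are usable. Starting from 26, the oxidation is run as before and the ketols are separated; 28 follows step 18, while the C8-epimeric ketol F4 (hydroxyl already cis to the C7 side chain) is acetylated with retention (Ac2O, DMAP, pyridine). Both paths return to the route at 29.

Further compounds
F1 | step 16 | trimethylsilyl ether of 23 | C[Si](C)(C)O[C@]1(/C=C\CCO[Si](C(C)C)(C(C)C)C(C)C)C(CO[Si](C(C)C)(C(C)C)C(C)C)=CCC[C@@]1(C)/C=C/OCc1ccc(OC)cc1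
F2 | step 16 | trimethylsilyl enol ether of 26 (C8=C9, oxygen cis to C7) | COc1ccc(CO[C@@H]2[C@H](CCO[Si](C(C)C)(C(C)C)C(C)C)/C=C(\O[Si](C)(C)C)/C(CO[Si](C(C)C)(C(C)C)C(C)C)=C\CC/C(C)=C\2)cc1
F3 | step 12 | (1S,6S)-6-(hydroxymethyl)-6-methyl-2-{[(triisopropylsilyl)oxy]methyl}-1-{4-[(triisopropylsilyl)oxy]but-1-yn-1-yl}cyclohex-2-en-1-ol | O[C@]1(C#CCCO[Si](C(C)C)(C(C)C)C(C)C)C(CO[Si](C(C)C)(C(C)C)C(C)C)=CCC[C@@]1(C)CO
F4 | step 17 | C8 epimer of 28 (hydroxyl cis to the C7 side chain) | COc1ccc(CO[C@@H]2[C@H](CCO[Si](C(C)C)(C(C)C)C(C)C)[C@H](O)C(=O)/C(CO[Si](C(C)C)(C(C)C)C(C)C)=C\CC/C(C)=C\2)cc1
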